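**Retrosynthetic overview**

1. The target is a cyclohex-3-ene, numbered here as: C1 bears the aroyl group (carbonyl carbon C7), C2 the 2,6-dihydroxy-3-cinnamoylphenyl ring, C3=C4(CH3), C5H2, and C6 the 4-hydroxyphenyl ring. The configuration is (1S,2S,6S), so the aroyl group is cis to the C6 aryl and trans to the C2 aryl. That is the pattern of a Z-enone; an E-chalcone cannot deliver it.
2. Lock: C7 and an extra ortho-oxygen on the C6 aryl are tied into a benzopyran ring (taken from umbelliferone). The ring is opened by hydrolysis after the key step and its oxygen is then removed (ArOH → ArOTf → ArH).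
3. Disconnections: chalcone C=C (late directed aldol condensation); C5–C6 and C1–C2 (flavylium ion 13 + aryl diene 12); C7–aryl (aryllithium + coumarin); diene–arene (Suzuki–Miyaura).
4. Ring order: pyran ring (coumarin → pyrylium) → cyclobutane C1–C4–C5–C6 (kinetic) → cyclohexene by two-atom ring expansion (C1–C4 broken, C1–C2 made) → pyran ring opened.
5. Enabling feature: the O+=C7 unit of the benzopyrylium/chromanylium ring. It makes C6 electrophilic, turns C1 into an enol-ether nucleophile and holds H-1/H-6 cis. As an acceptor next to C1, opposite the donor allyl system C4–C3–C2 (conjugated to the 2,6-dioxygenated aryl), it lets the cyclobutane bond C1–C4 ionise so that C1 re-closes on C2.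

Key step: step 9

Assumption (remark on the chemistry): the sense of induction of the chiral acid in step 9 cannot be predicted with certainty; the (R)-catalyst is written, and its mirror image would be used if it delivers the antipodal series.

**Route**

Step 1
Reactants: 1 4-bromobenzene-1,3-diol
Product: 2 1-bromo-2,4-bis(methoxymethoxy)benzene
Conditions: MOMCl, i-Pr2NEt, CH2Cl2, 0 °C → rt
Reagents that add atoms: chloromethyl methyl ether (MOMCl), COCCl
Why: Double O-alkylation of the phenols (Williamson-type acetal ether formation) should give MOM ethers that tolerate organolithium reagents and direct the later ortho-metalation.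

Step 2
Reactants: 2 1-bromo-2,4-bis(methoxymethoxy)benzene
Product: 3 1-bromo-2,4-bis(methoxymethoxy)-3-(3-methylbut-2-en-1-yl)benzene
Conditions: LiN(i-Pr)2, THF, −78 °C; then CuBr·SMe2 (10 mol%), prenyl bromide, −78 → 0 °C
Reagents that add atoms: prenyl bromide (1-bromo-3-methylbut-2-ene), CC(C)=CCBr
Why: Directed ortho-metalation should remove the proton between the two MOM-oxy groups (the bromine is meta, so neither exchange nor aryne formation is expected), and copper-catalysed allylation of the aryllithium should couple at the α-carbon of the prenyl unit.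

Step 3
Reactants: 4 7-hydroxy-2H-chromen-2-one (umbelliferone)
Product: 5 7-(methoxymethoxy)-2H-chromen-2-one
Conditions: MOMCl, i-Pr2NEt, CH2Cl2, 0 °C → rt
Reagents that add atoms: chloromethyl methyl ether (MOMCl), COCCl
Why: Williamson-type O-alkylation of the only phenol; this oxygen becomes the 4-hydroxyl of the C6 aryl ring.

Step 4
Reactants: 3 1-bromo-2,4-bis(methoxymethoxy)-3-(3-methylbut-2-en-1-yl)benzene; 5 7-(methoxymethoxy)-2H-chromen-2-one
Product: 6 2-[2,4-bis(methoxymethoxy)-3-(3-methylbut-2-en-1-yl)phenyl]-7-(methoxymethoxy)-2H-chromen-2-ol (racemic lactol; ring-chain tautomer of the (Z)-2-hydroxychalcone)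
Conditions: 3, n-BuLi, THF, −78 °C; then added to 5 (1.2 equiv), THF, −78 °C; sat. aq. NH4Cl; kept in the dark
Reagents that add atoms: none
Why: Bromine–lithium exchange and 1,2-addition of the aryllithium to the lactone carbonyl should stop after one addition, because the adduct opens to a (Z)-enone phenoxide whose push–pull conjugation deactivates the ketone; protonation closes it to the lactol, with the Z geometry inherited from the coumarin ring.

Step 5
Reactants: 7 1-(2,4-dihydroxyphenyl)ethan-1-one
Product: 8 1-(2,4-dihydroxy-3-iodophenyl)ethan-1-one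
Conditions: I2, HIO3, EtOH/H2O, rt → 40 °C
Reagents that add atoms: iodine, [I][I]; iodic acid, O=I(=O)O
Why: Electrophilic aromatic iodination should occur at the position flanked by both hydroxyl groups, with iodic acid re-oxidising iodide so that all iodine is used.

Step 6
Reactants: 8 1-(2,4-dihydroxy-3-iodophenyl)ethan-1-one
Product: 9 1-[3-iodo-2,4-bis(methoxymethoxy)phenyl]ethan-1-one
Conditions: NaH, MOMCl, DMF, 0 °C → rt
Reagents that add atoms: chloromethyl methyl ether (MOMCl), COCCl
Why: Williamson-type O-alkylation; the strong base is chosen because the 2-hydroxyl is hydrogen-bonded to the ketone and flanked by iodine.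

Step 7
Reactants: 10 2-methylbut-1-en-3-yne
Product: 11 4,4,5,5-tetramethyl-2-[(1E)-3-methylbuta-1,3-dien-1-yl]-1,3,2-dioxaborolane
Conditions: pinacolborane, Cp2Zr(H)Cl (5 mol%), Et3N (10 mol%), neat, 60 °C
Reagents that add atoms: pinacolborane, CC1(C)OBOC1(C)C
Why: Zirconium-catalysed syn-hydroboration of the terminal alkyne should give the E-dienylboronate regioselectively.

Step 8
Reactants: 9 1-[3-iodo-2,4-bis(methoxymethoxy)phenyl]ethan-1-one; 11 4,4,5,5-tetramethyl-2-[(1E)-3-methylbuta-1,3-dien-1-yl]-1,3,2-dioxaborolane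
Product: 12 1-{2,4-bis(methoxymethoxy)-3-[(1E)-3-methylbuta-1,3-dien-1-yl]phenyl}ethan-1-one
Conditions: PdCl2(dppf) (5 mol%), K2CO3, dioxane/H2O, 80 °C
Reagents that add atoms: none
Why: Suzuki–Miyaura coupling of the hindered aryl iodide with the alkenylboronate should proceed with retention of the E geometry.

Step 9
Reactants: 6 2-aryl-7-(methoxymethoxy)-2H-chromen-2-ol (lactol); 12 1-{2,4-bis(methoxymethoxy)-3-[(1E)-3-methylbuta-1,3-dien-1-yl]phenyl}ethan-1-one
Product: 16 (1S,2S,6S)-ketone phenol [2,4-bis(methoxymethoxy)-3-prenylbenzoyl on C1; 3-acetyl-2,6-bis(methoxymethoxy)phenyl on C2; 4-methyl on the C3=C4 alkene; 2-hydroxy-4-(methoxymethoxy)phenyl on C6], via flavylium ion 13 (not isolated), via cyclobutane-fused oxocarbenium ion 14 (not isolated), via ring-expanded oxocarbenium ion 15 (not isolated)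
Conditions: (R)-3,3'-bis(2,4,6-triisopropylphenyl)-BINOL N-triflylphosphoramide (10 mol%), 12 (2 equiv), 5 Å MS, CH2Cl2, dark, −78 → −40 °C, then 0 °C → rt; sat. aq. NaHCO3
Reagents that add atoms: water, O (re-supplies on hydrolysis the oxygen atom that 6 loses on ionisation)
Why: Proposed new method: the chiral acid ionises lactol 6 to flavylium ion 13 (contact ion pair), the CH2 terminus C5 of the s-trans diene 12 adds to C6, and the resulting transoid allyl cation, which cannot reach C1 through C2, is captured at C4 by the enol-ether carbon C1 of the new 4H-chromene (4-exo-trig, enolexo) to give cyclobutane 14. In 14 the bond C1–C4 lies between the C7 oxocarbenium acceptor and the donor allyl system C4–C3–C2 conjugated to the 2,6-dioxygenated aryl ring, so it should re-ionise until the cisoid cation closes at C2 (6-endo-trig, enolexo), which expands the four-membered ring by C3 and C2 to cyclohexene 15; water then opens the pyran ring to 16. The closest known reaction types are the alkylation of flavylium ions at position 4 by electron-rich vinylarenes, chiral-counter-anion control of additions to benzopyrylium ions, the polar [2+2] addition of strong electrophiles to s-trans dienes whose vinylcyclobutane adducts rearrange to the formal [4+2] cyclohexenes, and the acid-promoted 1,3-shift of donor–acceptor vinylcyclobutanes. C6 is set by the chiral counter-anion in the first C–C bond formation; C1 is set by the ring fusion, because both closures can only occur on the face of the planar chromene that carries the C5 tether (H-1 cis to H-6, hence aroyl cis to the C6 aryl); C2 should be set under reversible C1–C2 ionisation in favour of the isomer with the aryl group anti to C7. The step needs attack at C6 (position 4 of the pyrylium ring) rather than at C7 (secured by the bulky 2-aryl group), four- before six-ring closure (secured by the s-trans diene) and no proton loss from C1 of 15 (secured by the base-free medium and the non-basic counter-anion).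

Step 10
Reactants: 16 (1S,2S,6S)-ketone phenol
Product: 17 (1S,2S,6S)-aryl triflate [as 16 but with 4-(methoxymethoxy)-2-(trifluoromethanesulfonyloxy)phenyl on C6]
Conditions: PhNTf2, Et3N, DMAP (cat.), CH2Cl2, 0 °C → rt
Reagents that add atoms: N-phenylbis(trifluoromethanesulfonimide), O=S(=O)(N(c1ccccc1)S(=O)(=O)C(F)(F)F)C(F)(F)F
Why: Mild sulfonylation of the single phenol (through its ring-opened phenoxide) avoids the acidic conditions that could dehydrate the cyclic hemiketal form and scramble C1.

Step 11
Reactants: 17 (1S,2S,6S)-aryl triflate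
Product: 18 (1S,2S,6S)-ketone [as 16 but with 4-(methoxymethoxy)phenyl on C6]
Conditions: Pd(OAc)2 (5 mol%), dppf (10 mol%), HCO2H, Et3N, DMF, 70 °C
Reagents that add atoms: none
Why: Palladium-catalysed formate reduction of the aryl triflate (oxidative addition, formate decarboxylation, C–H reductive elimination) should remove the lock oxygen without touching the alkenes, ketones or MOM ethers.

Step 12
Reactants: 19 2,4-dihydroxybenzaldehyde
Product: 20 2,4-bis(methoxymethoxy)benzaldehyde
Conditions: MOMCl, i-Pr2NEt, CH2Cl2, 0 → 40 °C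
Reagents that add atoms: chloromethyl methyl ether (MOMCl), COCCl
Why: Williamson-type O-alkylation of both phenols, with excess reagent and warming to overcome the hydrogen-bonded 2-hydroxyl.

Step 13
Reactants: 18 (1S,2S,6S)-ketone; 20 2,4-bis(methoxymethoxy)benzaldehyde
Product: 21 hepta-MOM ether of the target [(1S,2S,6S); (E)-3-[2,4-bis(methoxymethoxy)phenyl]prop-2-enoyl group on the C2 aryl ring]
Conditions: LiN(SiMe3)2 (1.05 equiv), THF, −78 °C; 20; then MsCl, Et3N, −78 → 0 °C
Reagents that add atoms: none
Why: Kinetic deprotonation should select the methyl ketone over the hindered tertiary C1–H, and the directed aldol addition followed by mesylation and E1cB elimination (a Claisen–Schmidt condensation in stepwise form) should give the E-enone without equilibrating C1.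

Step 14
Reactants: 21 hepta-MOM ether of the target
Product: 22 target, (1S,2S,6S)-configured heptaphenol (CNP0218862.3)
Conditions: 3 M aq. HCl, MeOH, 40 °C, dark
Reagents that add atoms: none
Why: Acid-catalysed transacetalisation to methanol should cleave all seven MOM ethers under conditions mild enough to spare the prenyl group, the ring alkene, the enone and the C1 stereocentre.

**Compound list**

1 | 4-bromobenzene-1,3-diol | Oc1ccc(Br)c(O)c1 | starting material
2 | 1-bromo-2,4-bis(methoxymethoxy)benzene | COCOc1ccc(Br)c(OCOC)c1 | intermediate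
3 | 1-bromo-2,4-bis(methoxymethoxy)-3-(3-methylbut-2-en-1-yl)benzene | COCOc1ccc(Br)c(OCOC)c1CC=C(C)C | intermediate
4 | 7-hydroxy-2H-chromen-2-one (umbelliferone) | O=c1ccc2ccc(O)cc2o1 | starting material
5 | 7-(methoxymethoxy)-2H-chromen-2-one | COCOc1ccc2ccc(=O)oc2c1 | intermediate
6 | 2-[2,4-bis(methoxymethoxy)-3-(3-methylbut-2-en-1-yl)phenyl]-7-(methoxymethoxy)-2H-chromen-2-ol (racemic lactol, in equilibrium with the (Z)-2-hydroxychalcone) | OC1(c2ccc(OCOC)c(CC=C(C)C)c2OCOC)C=Cc2ccc(OCOC)cc2O1 | intermediate
7 | 1-(2,4-dihydroxyphenyl)ethan-1-one | CC(=O)c1ccc(O)cc1O | starting material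
8 | 1-(2,4-dihydroxy-3-iodophenyl)ethan-1-one | CC(=O)c1ccc(O)c([I])c1O | intermediate
9 | 1-[3-iodo-2,4-bis(methoxymethoxy)phenyl]ethan-1-one | CC(=O)c1ccc(OCOC)c([I])c1OCOC | intermediate
10 | 2-methylbut-1-en-3-yne | C=C(C)C#C | starting material
11 | 4,4,5,5-tetramethyl-2-[(1E)-3-methylbuta-1,3-dien-1-yl]-1,3,2-dioxaborolane | C=C(C)/C=C/B1OC(C)(C)C(C)(C)O1 | intermediate
12 | 1-{2,4-bis(methoxymethoxy)-3-[(1E)-3-methylbuta-1,3-dien-1-yl]phenyl}ethan-1-one | CC(=O)c1ccc(OCOC)c(/C=C/C(C)=C)c1OCOC | intermediate
13 | flavylium ion: 2-[2,4-bis(methoxymethoxy)-3-prenylphenyl]-7-(methoxymethoxy)chromenylium (ion pair with the chiral phosphoramidate; cation shown) | COCOc1ccc2ccc(-c3ccc(OCOC)c(CC=C(C)C)c3OCOC)[o+]c2c1 | intermediate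
14 | cyclobutane-fused oxocarbenium ion: cyclobutane C1–C4–C5–C6 cis-fused at C1–C6 to the 2-aryl-7-(methoxymethoxy)chroman-2-ylium ring; C4 bears CH3 and the (E)-2-[3-acetyl-2,6-bis(methoxymethoxy)phenyl]vinyl group (C4 epimers; cation shown) | COCOc1ccc2c(c1)[O+]=C(c1ccc(OCOC)c(CC=C(C)C)c1OCOC)[C@H]1[C@@H]2CC1(C)/C=C/c1c(OCOC)ccc(C(C)=O)c1OCOC | intermediate
15 | ring-expanded oxocarbenium ion: cyclohexene cis-fused at C1–C6 to the 2-aryl-7-(methoxymethoxy)chroman-2-ylium ring; 3-acetyl-2,6-bis(methoxymethoxy)phenyl on C2, anti to C7; CH3 on C4 (cation shown) | COCOc1ccc2c(c1)[O+]=C(c1ccc(OCOC)c(CC=C(C)C)c1OCOC)[C@@H]1[C@@H](c3c(OCOC)ccc(C(C)=O)c3OCOC)C=C(C)C[C@H]21 | intermediate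
16 | {(1S,2S,6S)-2-[3-acetyl-2,6-bis(methoxymethoxy)phenyl]-6-[2-hydroxy-4-(methoxymethoxy)phenyl]-4-methylcyclohex-3-en-1-yl}[2,4-bis(methoxymethoxy)-3-(3-methylbut-2-en-1-yl)phenyl]methanone | CC(C)=CCc1c(OCOC)ccc(C(=O)[C@@H]2[C@@H](c3c(OCOC)ccc(C(C)=O)c3OCOC)C=C(C)C[C@@H]2c2ccc(OCOC)cc2O)c1OCOC | intermediate
17 | aryl triflate of 16: 2-{(1S,2S,6S)-…cyclohex-3-en-1-yl}-5-(methoxymethoxy)phenyl trifluoromethanesulfonate | CC(C)=CCc1c(OCOC)ccc(C(=O)[C@@H]2[C@@H](c3c(OCOC)ccc(C(C)=O)c3OCOC)C=C(C)C[C@@H]2c2ccc(OCOC)cc2OS(=O)(=O)C(F)(F)F)c1OCOC | intermediate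
18 | {(1S,2S,6S)-2-[3-acetyl-2,6-bis(methoxymethoxy)phenyl]-6-[4-(methoxymethoxy)phenyl]-4-methylcyclohex-3-en-1-yl}[2,4-bis(methoxymethoxy)-3-(3-methylbut-2-en-1-yl)phenyl]methanone | CC(C)=CCc1c(OCOC)ccc(C(=O)[C@@H]2[C@@H](c3c(OCOC)ccc(C(C)=O)c3OCOC)C=C(C)C[C@@H]2c2ccc(OCOC)cc2)c1OCOC | intermediate
19 | 2,4-dihydroxybenzaldehyde | O=Cc1ccc(O)cc1O | starting material
20 | 2,4-bis(methoxymethoxy)benzaldehyde | COCOc1ccc(C=O)c(OCOC)c1 | intermediate
21 | hepta-MOM ether of the target, (1S,2S,6S), E-enone | CC(C)=CCc1c(OCOC)ccc(C(=O)[C@@H]2[C@@H](c3c(OCOC)ccc(C(=O)/C=C/c4ccc(OCOC)cc4OCOC)c3OCOC)C=C(C)C[C@@H]2c2ccc(OCOC)cc2)c1OCOC | intermediate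
22 | target CNP0218862.3, (1S,2S,6S) | CC(C)=CCc1c(O)ccc(C(=O)[C@@H]2[C@@H](c3c(O)ccc(C(=O)/C=C/c4ccc(O)cc4O)c3O)C=C(C)C[C@@H]2c2ccc(O)cc2)c1O | target

**Step count and risks**

Total step count: 14. Longest linear sequence: 8 steps (1 → 2 → 3 → 6 → 16 → 17 → 18 → 21 → 22; the branch from 7 is equally long).

Steps most likely to fail:

Step 9 (Proposed new method). The cascade may be diverted by cationic oligomerisation of the diene, by addition at C7 instead of C6 of the pyrylium ring, by proton loss from the allyl cation, by proton loss and re-protonation at C1 of 15 (which would scramble the ring fusion), or by poor facial discrimination in the ion pair. The fallback uses known chemistry and sets out from 5 and 12. A high-pressure Diels–Alder reaction (12–15 kbar, CH2Cl2, 60 °C), with coumarin 5 as a Z-locked dienophile, should give the cis-fused exo lactone F1 as a racemate, to be separated from the endo isomer. Treatment of F1 with LiN(SiMe3)2 (1 equiv, −78 °C, to mask the acetyl group as its lithium enolate) and then with the aryllithium made from 3 and n-BuLi should open the lactone to the ketone phenol as a racemate, that is 16 together with its enantiomer F2. Preparative chromatography on a chiral stationary phase removes F2, and the route is rejoined at 16.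

Step 4. The adduct may take up a second aryllithium, or the (Z)-enone may isomerise to the E-isomer, which cannot close to the lactol. The fallback sets out from 3 and 19. Bromine–lithium exchange on 3 and acylation with N-methoxy-N-methylacetamide should give the acetophenone F3. Selective 4-O-alkylation of 19 (MOMCl, K2CO3, acetone) should give the salicylaldehyde F4. Claisen–Schmidt condensation (KOH, EtOH) should then give the (E)-2-hydroxychalcone F5. Irradiation of F5 at 405 nm in MeCN isomerises it to the Z-enone, which closes to the lactol, so the route is rejoined at 6.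

Step 13. Enolisation may not stay at the methyl ketone, with epimerisation at C1 or aldol addition at the wrong ketone. The fallback sets out from 12 and 20 and forms the enone before any stereocentre exists. Claisen–Schmidt condensation (KOH, EtOH/H2O) should give the diene chalcone F6. Reaction of F6 with 6 under the conditions of step 9 should give the ketone phenol F7. Triflation as in step 10 should give the aryl triflate F8, and formate reduction as in step 11 (kept at the lowest workable temperature to spare the enone) rejoins the route at 21.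

**Further compounds**

F1 | step 9 | racemic cis-fused exo lactone: 10-[3-acetyl-2,6-bis(methoxymethoxy)phenyl]-3-(methoxymethoxy)-8-methyl-6a,7,10,10a-tetrahydro-6H-benzo[c]chromen-6-one (relative configuration shown) | COCOc1ccc2c(c1)OC(=O)[C@@H]1[C@@H](c3c(OCOC)ccc(C(C)=O)c3OCOC)C=C(C)C[C@H]21
F2 | step 9 | enantiomer of 16, (1R,2R,6R), formed together with 16 as the racemate | CC(C)=CCc1c(OCOC)ccc(C(=O)[C@H]2[C@H](c3c(OCOC)ccc(C(C)=O)c3OCOC)C=C(C)C[C@H]2c2ccc(OCOC)cc2O)c1OCOC
F3 | step 4 | 1-[2,4-bis(methoxymethoxy)-3-(3-methylbut-2-en-1-yl)phenyl]ethan-1-one | CC(=O)c1ccc(OCOC)c(CC=C(C)C)c1OCOC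
F4 | step 4 | 2-hydroxy-4-(methoxymethoxy)benzaldehyde | COCOc1ccc(C=O)c(O)c1
F5 | step 4 | (E)-1-[2,4-bis(methoxymethoxy)-3-(3-methylbut-2-en-1-yl)phenyl]-3-[2-hydroxy-4-(methoxymethoxy)phenyl]prop-2-en-1-one | COCOc1ccc(/C=C/C(=O)c2ccc(OCOC)c(CC=C(C)C)c2OCOC)c(O)c1
F6 | step 13 | (E)-1-{2,4-bis(methoxymethoxy)-3-[(1E)-3-methylbuta-1,3-dien-1-yl]phenyl}-3-[2,4-bis(methoxymethoxy)phenyl]prop-2-en-1-one | C=C(C)/C=C/c1c(OCOC)ccc(C(=O)/C=C/c2ccc(OCOC)cc2OCOC)c1OCOC
F7 | step 13 | (1S,2S,6S)-ketone phenol carrying the protected chalcone on the C2 aryl ring and 2-hydroxy-4-(methoxymethoxy)phenyl on C6 | CC(C)=CCc1c(OCOC)ccc(C(=O)[C@@H]2[C@@H](c3c(OCOC)ccc(C(=O)/C=C/c4ccc(OCOC)cc4OCOC)c3OCOC)C=C(C)C[C@@H]2c2ccc(OCOC)cc2O)c1OCOC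
F8 | step 13 | aryl triflate of F7 | CC(C)=CCc1c(OCOC)ccc(C(=O)[C@@H]2[C@@H](c3c(OCOC)ccc(C(=O)/C=C/c4ccc(OCOC)cc4OCOC)c3OCOC)C=C(C)C[C@@H]2c2ccc(OCOC)cc2OS(=O)(=O)C(F)(F)F)c1OCOC
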